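**Strategy.** The route rests on cutting the bond between the methyl-bearing alkene carbon of the diene nearest the core and the CH2 next to the methyl-bearing side-chain stereocentre. That alkene carbon is brought in as the CBr2 carbon of a 1,1-dibromo-1,3-diene: in one flask the alkylzinc made from the iodide of the finished peroxylactone core replaces the bromine trans to the dienyl chain, and methylzinc chloride then replaces the other with retention. The step exploits that this carbon carries CH3 cis and CH2 trans to the chain, and it is mild enough for the O–O bond of the 1,2-dioxane ring and the fused γ-lactone ring.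

Key step: step 15

Remark: core locants used below are O1–O2–C3–C4–C4a(–O5–C6(=O)–C7–)C7a; compounds 1, 3, 6, 20 and 21 are taken as commercial, and the C3 configuration rests on the assumption that methyl enters the peroxycarbenium ion of step 10 axially.

**Step 1**
Reactants: 1 (S)-3-bromo-2-methylpropan-1-ol
Product: 2 (S)-(3-bromo-2-methylpropoxy)(tert-butyl)diphenylsilane
Conditions: TBDPSCl, imidazole, CH2Cl2, 23 °C
Reagents that add atoms: tert-butyl(chloro)diphenylsilane, CC(C)(C)[Si](Cl)(c1ccccc1)c1ccccc1
Why: Imidazole-promoted silylation of a primary alcohol, which leaves the stereocentre and the bromide untouched.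

**Step 2**
Reactants: 2 (S)-(3-bromo-2-methylpropoxy)(tert-butyl)diphenylsilane; 3 1,3-dithiane
Product: 5 (R)-tert-butyl[3-(1,3-dithian-2-yl)-2-methylpropoxy]diphenylsilane, via 2-lithio-1,3-dithiane 4 (not isolated)
Conditions: n-BuLi, THF, −30 °C; then 2, −78 → 0 °C
Reagents that add atoms: none
Why: Corey–Seebach alkylation, in which the lithiated dithiane displaces the primary bromide by SN2, so that the dithiane carbon becomes the future C3 and the stereocentre is not involved (the descriptor changes only by priority).

**Step 3**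
Reactants: 6 (S)-2-methylglycidol
Product: 7 triethyl{[(2R)-2-methyloxiran-2-yl]methoxy}silane (triethylsilyl ether of 6, same arrangement in space)
Conditions: Et3SiCl, imidazole, CH2Cl2, 0 °C
Reagents that add atoms: chlorotriethylsilane, CC[Si](Cl)(CC)CC
Why: Silylation of the primary alcohol masks the hydroxyl and prevents Payne rearrangement in the next step.

**Step 4**
Reactants: 5 (R)-tert-butyl[3-(1,3-dithian-2-yl)-2-methylpropoxy]diphenylsilane; 7 triethylsilyl ether of (S)-2-methylglycidol
Product: 9 (2R)-1-{2-[(2R)-3-(tert-butyldiphenylsilyloxy)-2-methylpropyl]-1,3-dithian-2-yl}-2-methyl-3-(triethylsilyloxy)propan-2-ol, via lithiated dithiane 8 (not isolated)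
Conditions: t-BuLi, THF/HMPA (10:1), −78 °C; then 7, −78 → −20 °C; H2O
Reagents that add atoms: none
Why: Corey–Seebach epoxide opening, in which the 2-lithio-2-alkyldithiane attacks the unsubstituted CH2 of the 2,2-disubstituted epoxide, so the quaternary carbinol centre of 6 (future C4a) is carried over unchanged.

**Step 5**
Reactants: 9 dithiane adduct
Product: 10 (2R)-3-{2-[(2R)-3-(tert-butyldiphenylsilyloxy)-2-methylpropyl]-1,3-dithian-2-yl}-2-methylpropane-1,2-diol
Conditions: PPTS (cat.), MeOH, 0 → 23 °C
Reagents that add atoms: none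
Why: Acid-catalysed methanolysis removes the primary triethylsilyl ether much faster than the TBDPS ether.

**Step 6**
Reactants: 10 diol
Product: 11 (2R)-3-{2-[(2R)-3-(tert-butyldiphenylsilyloxy)-2-methylpropyl]-1,3-dithian-2-yl}-2-hydroxy-2-methylpropanal
Conditions: (COCl)2, DMSO, CH2Cl2, −78 °C; Et3N
Reagents that add atoms: none
Why: Swern oxidation converts the primary alcohol to the aldehyde while the tertiary alcohol and the dithiane are inert, and the α-carbon has no hydrogen to epimerise.

**Step 7**
Reactants: 11 α-hydroxy aldehyde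
Product: 13 (5R)-5-({2-[(2R)-3-(tert-butyldiphenylsilyloxy)-2-methylpropyl]-1,3-dithian-2-yl}methyl)-5-methylfuran-2(5H)-one, via acyl ylide ester 12 (not isolated)
Conditions: Ph3P=C=C=O, toluene, 90 °C
Reagents that add atoms: (triphenylphosphoranylidene)ketene, O=C=C=P(c1ccccc1)(c1ccccc1)c1ccccc1
Why: The tertiary hydroxyl adds to the cumulated ylide to give a phosphoranylidene acetate, and an intramolecular Wittig reaction with the neighbouring aldehyde closes the butenolide under neutral conditions.

**Step 8**
Reactants: 13 butenolide dithiane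
Product: 14 (5R)-5-[(4R)-5-(tert-butyldiphenylsilyloxy)-4-methyl-2-oxopentyl]-5-methylfuran-2(5H)-one
Conditions: PhI(OCOCF3)2, MeCN/H2O (9:1), 0 °C
Reagents that add atoms: water, O
Why: Oxidative hydrolysis of the dithioketal with a hypervalent iodine reagent frees the ketone without base, which the β-acyloxy ketone would not tolerate.

**Step 9**
Reactants: 14 keto butenolide
Product: 16 (4aR,7aR)-3-[(2R)-3-(tert-butyldiphenylsilyloxy)-2-methylpropyl]-3-methoxy-4a-methyl-tetrahydrofuro[3,2-c][1,2]dioxin-6-one (cis-fused 1,2-dioxane/γ-lactone, either configuration at C3), via methoxy hydroperoxide 15 (not isolated)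
Conditions: urea–H2O2, Sc(OTf)3 (cat.), MeOH, 23 °C; then Et2NH (cat.), CF3CH2OH, 23 °C
Reagents that add atoms: hydrogen peroxide, OO; methanol, CO
Why: Lewis-acid-catalysed hydroperoxyketalisation of the ketone is followed by a 6-exo-trig intramolecular oxa-Michael addition of the OOH group to the butenolide, in which the short tether allows delivery only to the face cis to C4, so the ring fusion is cis and C7a becomes (R); the C3 configuration is immaterial because C3 is ionised in step 10.

**Step 10**
Reactants: 16 bicyclic methoxy peroxyketal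
Product: 17 (3R,4aR,7aR)-3-[(2R)-3-(tert-butyldiphenylsilyloxy)-2-methylpropyl]-3,4a-dimethyl-tetrahydrofuro[3,2-c][1,2]dioxin-6-one
Conditions: Me2Zn (3 equiv), TiCl4 (2.2 equiv), CH2Cl2, −78 °C
Reagents that add atoms: dimethylzinc, C[Zn]C
Why: Proposed new method: TiCl4 should ionise the methoxy group to a cyclic peroxycarbenium ion that is captured by MeTiCl3 formed in the flask, and the ion should react through the half-chair leading to the chair with the C4a–O5 bond axial and the C4a methyl equatorial, so methyl enters axially on the face of the lactone oxygen, the side chain ends equatorial and C3 becomes (R) from either epimer of 16 (the bulky TBDPS ether is not expected to participate); the closest known reaction types are the Lewis-acid-mediated Sakurai-type allylation of 3-alkoxy-1,2-dioxanes through peroxycarbenium ions and the Me2Zn/TiCl4 methylation of tertiary ethers and ketals.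

**Step 11**
Reactants: 17 C-methyl peroxylactone silyl ether
Product: 18 (3R,4aR,7aR)-3-[(2R)-3-hydroxy-2-methylpropyl]-3,4a-dimethyl-tetrahydrofuro[3,2-c][1,2]dioxin-6-one
Conditions: HF·pyridine, pyridine/THF, 0 → 23 °C
Reagents that add atoms: none
Why: Fluoride-mediated desilylation under buffered, non-basic conditions spares the β-peroxy lactone, which a basic fluoride source could open by elimination.

**Step 12**
Reactants: 18 primary alcohol
Product: 19 (3R,4aR,7aR)-3-[(2R)-3-iodo-2-methylpropyl]-3,4a-dimethyl-tetrahydrofuro[3,2-c][1,2]dioxin-6-one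
Conditions: PPh3, I2, imidazole, CH2Cl2, 0 °C (18 added last)
Reagents that add atoms: iodine, II
Why: Appel-type iodination through the alkoxyphosphonium salt, with the phosphine consumed by iodine before the alcohol is added so that no free phosphine meets the hindered dialkyl peroxide.

**Step 13**
Reactants: 20 phenylacetaldehyde; 21 2-(triphenylphosphoranylidene)propanal
Product: 22 (E)-2-methyl-4-phenylbut-2-enal
Conditions: toluene, 80 °C
Reagents that add atoms: none
Why: Wittig reaction of a stabilised formyl ylide, which should give the (E)-enal under thermodynamic control of the oxaphosphetane.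

**Step 14**
Reactants: 22 (E)-2-methyl-4-phenylbut-2-enal
Product: 23 (3E)-1,1-dibromo-3-methyl-5-phenylpenta-1,3-diene
Conditions: CBr4, PPh3, CH2Cl2, 0 °C
Reagents that add atoms: tetrabromomethane, BrC(Br)(Br)Br
Why: Ramirez dibromo-olefination (first stage of the Corey–Fuchs sequence) converts the aldehyde to the gem-dibromoalkene without touching the existing (E)-alkene.

**Step 15**
Reactants: 19 core iodide; 23 (3E)-1,1-dibromo-3-methyl-5-phenylpenta-1,3-diene
Product: 26 target, via alkylzinc iodide 24 (not isolated), via bromodiene 25 (not isolated)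
Conditions: Zn dust (activated with BrCH2CH2Br, Me3SiCl), LiCl, THF, 25 °C; then 23, PdCl2(DPEphos) (5 mol%), THF/DMF, 0 → 23 °C; then MeZnCl, Pd(P(t-Bu)3)2 (5 mol%), 23 °C
Reagents that add atoms: methylzinc chloride, C[Zn]Cl
Why: Zinc inserts into the primary C–I bond of 19 to give 24; zerovalent palladium formed from PdCl2(DPEphos) adds oxidatively to the C–Br bond of 23 that lies trans to the dienyl substituent, and transmetalation with 24 followed by reductive elimination forms the C(sp3)–C(sp2) bond to give 25; Pd(P(t-Bu)3)2 then activates the remaining hindered C–Br bond and MeZnCl delivers methyl with retention. The closest known reaction type is the palladium-catalysed trans-selective Negishi monoalkylation of 1,1-dibromo-1-alkenes with β-branched alkylzinc reagents followed by stereoretentive methylation, fed here by a LiCl-mediated zinc insertion. No ring is closed. No stereocentre is formed; the geometry of the new trisubstituted alkene is controlled by the (E)-methyl-substituted alkenyl group of 23, which shields the cis bromine in the first coupling, and by the bulky monophosphine catalyst, which suppresses isomerisation of the alkenylpalladium in the second. The step needs chemoselectivity for C–I over the O–O bond and the lactone: insertion into an unhindered primary iodide at room temperature without a proton source should outpace electron transfer to the hindered secondary–tertiary dialkyl peroxide, and alkylzinc halides neither add to lactones nor remove the α-protons whose loss would open the β-peroxy lactone.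

**Compound list**

1 | (S)-3-bromo-2-methylpropan-1-ol | OC[C@H](C)CBr | starting material
2 | (S)-(3-bromo-2-methylpropoxy)(tert-butyl)diphenylsilane | CC(C)(C)[Si](c1ccccc1)(c1ccccc1)OC[C@H](C)CBr | intermediate
3 | 1,3-dithiane | C1CSCSC1 | starting material
4 | 2-lithio-1,3-dithiane | [Li]C1SCCCS1 | intermediate
5 | (R)-tert-butyl[3-(1,3-dithian-2-yl)-2-methylpropoxy]diphenylsilane | CC(C)(C)[Si](c1ccccc1)(c1ccccc1)OC[C@H](C)CC1SCCCS1 | intermediate
6 | (S)-2-methylglycidol | C[C@]1(CO)CO1 | starting material
7 | triethyl{[(2R)-2-methyloxiran-2-yl]methoxy}silane | C[C@]1(CO[Si](CC)(CC)CC)CO1 | intermediate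
8 | 2-lithio derivative of 5 | CC(C)(C)[Si](c1ccccc1)(c1ccccc1)OC[C@H](C)CC1([Li])SCCCS1 | intermediate
9 | (2R)-1-{2-[(2R)-3-(tert-butyldiphenylsilyloxy)-2-methylpropyl]-1,3-dithian-2-yl}-2-methyl-3-(triethylsilyloxy)propan-2-ol | CC(C)(C)[Si](c1ccccc1)(c1ccccc1)OC[C@H](C)CC1(C[C@@](C)(O)CO[Si](CC)(CC)CC)SCCCS1 | intermediate
10 | (2R)-3-{2-[(2R)-3-(tert-butyldiphenylsilyloxy)-2-methylpropyl]-1,3-dithian-2-yl}-2-methylpropane-1,2-diol | CC(C)(C)[Si](c1ccccc1)(c1ccccc1)OC[C@H](C)CC1(C[C@@](C)(O)CO)SCCCS1 | intermediate
11 | (2R)-3-{2-[(2R)-3-(tert-butyldiphenylsilyloxy)-2-methylpropyl]-1,3-dithian-2-yl}-2-hydroxy-2-methylpropanal | CC(C)(C)[Si](c1ccccc1)(c1ccccc1)OC[C@H](C)CC1(C[C@@](C)(O)C=O)SCCCS1 | intermediate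
12 | (triphenylphosphoranylidene)acetate ester of the tertiary hydroxyl of 11 | CC(C)(C)[Si](c1ccccc1)(c1ccccc1)OC[C@H](C)CC1(C[C@@](C)(OC(=O)C=P(c2ccccc2)(c2ccccc2)c2ccccc2)C=O)SCCCS1 | intermediate
13 | (5R)-5-({2-[(2R)-3-(tert-butyldiphenylsilyloxy)-2-methylpropyl]-1,3-dithian-2-yl}methyl)-5-methylfuran-2(5H)-one | CC(C)(C)[Si](c1ccccc1)(c1ccccc1)OC[C@H](C)CC1(C[C@@]2(C)OC(=O)C=C2)SCCCS1 | intermediate
14 | (5R)-5-[(4R)-5-(tert-butyldiphenylsilyloxy)-4-methyl-2-oxopentyl]-5-methylfuran-2(5H)-one | CC(C)(C)[Si](c1ccccc1)(c1ccccc1)OC[C@H](C)CC(=O)C[C@@]1(C)OC(=O)C=C1 | intermediate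
15 | methoxy hydroperoxide (hydroperoxy methyl ketal) of 14, either configuration at the ketal carbon | CC(C)(C)[Si](c1ccccc1)(c1ccccc1)OC[C@H](C)CC(OC)(OO)C[C@@]1(C)OC(=O)C=C1 | intermediate
16 | (4aR,7aR)-3-[(2R)-3-(tert-butyldiphenylsilyloxy)-2-methylpropyl]-3-methoxy-4a-methyl-tetrahydrofuro[3,2-c][1,2]dioxin-6-one, C3 epimers | CC(C)(C)[Si](c1ccccc1)(c1ccccc1)OC[C@H](C)CC1(OC)C[C@@]2(C)OC(=O)C[C@H]2OO1 | intermediate
17 | (3R,4aR,7aR)-3-[(2R)-3-(tert-butyldiphenylsilyloxy)-2-methylpropyl]-3,4a-dimethyl-tetrahydrofuro[3,2-c][1,2]dioxin-6-one | CC(C)(C)[Si](c1ccccc1)(c1ccccc1)OC[C@H](C)C[C@]1(C)C[C@@]2(C)OC(=O)C[C@H]2OO1 | intermediate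
18 | (3R,4aR,7aR)-3-[(2R)-3-hydroxy-2-methylpropyl]-3,4a-dimethyl-tetrahydrofuro[3,2-c][1,2]dioxin-6-one | OC[C@H](C)C[C@]1(C)C[C@@]2(C)OC(=O)C[C@H]2OO1 | intermediate
19 | (3R,4aR,7aR)-3-[(2R)-3-iodo-2-methylpropyl]-3,4a-dimethyl-tetrahydrofuro[3,2-c][1,2]dioxin-6-one | IC[C@H](C)C[C@]1(C)C[C@@]2(C)OC(=O)C[C@H]2OO1 | intermediate
20 | phenylacetaldehyde | O=CCc1ccccc1 | starting material
21 | 2-(triphenylphosphoranylidene)propanal | CC(C=O)=P(c1ccccc1)(c1ccccc1)c1ccccc1 | starting material
22 | (E)-2-methyl-4-phenylbut-2-enal | O=C/C(C)=C/Cc1ccccc1 | intermediate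
23 | (3E)-1,1-dibromo-3-methyl-5-phenylpenta-1,3-diene | BrC(Br)=C/C(C)=C/Cc1ccccc1 | intermediate
24 | alkylzinc iodide from 19 | I[Zn]C[C@H](C)C[C@]1(C)C[C@@]2(C)OC(=O)C[C@H]2OO1 | intermediate
25 | (3R,4aR,7aR)-3-[(2R,4Z,6E)-4-bromo-2,6-dimethyl-8-phenylocta-4,6-dien-1-yl]-3,4a-dimethyl-tetrahydrofuro[3,2-c][1,2]dioxin-6-one | CC(=C\Cc1ccccc1)/C=C(\Br)C[C@H](C)C[C@]1(C)C[C@@]2(C)OC(=O)C[C@H]2OO1 | intermediate
26 | (3R,4aR,7aR)-3,4a-dimethyl-3-[(2S,4E,6E)-2,4,6-trimethyl-8-phenylocta-4,6-dien-1-yl]-tetrahydrofuro[3,2-c][1,2]dioxin-6-one | CC(=C\Cc1ccccc1)/C=C(\C)C[C@H](C)C[C@]1(C)C[C@@]2(C)OC(=O)C[C@H]2OO1 | target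

**Totals.** Total step count: 15. Longest linear sequence: 12 steps (steps 1, 2, 4–12 and 15).

**Steps most likely to fail**

Step 10 (proposed new method). After ionisation the peroxycarbenium ion may lose a proton, or suffer O–O heterolysis with carbon migration, faster than it captures methyl, or the capture may not be face-selective. The fallback uses known chemistry and gives up control at C3. It sets out from ketone 14. Takai–Lombardo methylenation (Zn, CH2Br2, TiCl4) should give the 1,1-disubstituted alkene F1. Mukaiyama–Isayama hydroperoxysilylation (Co(thd)2, thd = 2,2,6,6-tetramethylheptane-3,5-dionate, O2, Et3SiH) should give the triethylsilyl peroxide F2 as both epimers at the new quaternary carbon. Methanolysis (cat. HCl, MeOH) should free the tertiary hydroperoxide F3. Et2NH in CF3CH2OH should then close the dioxane by the oxa-Michael addition of step 9, giving 17 together with its C3 epimer, the epi-peroxylactone F4, which would be removed by chromatography. The route is rejoined at 17.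

Step 15 (key step). The O–O bond may be cleaved reductively by zinc metal or by electron-rich zerovalent palladium, the carbon–zinc bond may attack the peroxide intramolecularly, or alkene geometry may erode in the second coupling. The fallback sets out from 23 and 19 and uses the core iodide as the electrophile, with no zinc metal and no alkylzinc. The second stage of the Corey–Fuchs sequence (n-BuLi, then MeI) should convert 23 into the enyne F5. Hydrozirconation with Cp2Zr(H)Cl should place zirconium on the methyl-bearing alkyne carbon, syn to the new hydrogen, giving the alkenylzirconocene chloride F6, used in solution. Coupling of F6 with 19 under Pd(acac)2/LiBr catalysis (THF/NMP, 55 °C) should then form the same bond with retention of alkene geometry and arrive directly at 26.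

Step 9. Before the hydroperoxide is in place the β-acyloxy ketone may expel the lactone carboxylate by elimination or close onto the butenolide through its enol, and over-addition of hydrogen peroxide may compete with mixed-ketal formation. The fallback sets out from dithiane 13 and never liberates the ketone. Oxidative unmasking with PhI(OCOCF3)2 in dry methanol should give the dimethyl ketal F7. Acid-catalysed exchange of one methoxy group with anhydrous ethereal H2O2 should give the methoxy hydroperoxide 15, where the route is rejoined before the amine-promoted cyclisation of step 9.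

**Further compounds**

F1 | step 10 | (5R)-5-[(4R)-5-(tert-butyldiphenylsilyloxy)-4-methyl-2-methylidenepentyl]-5-methylfuran-2(5H)-one | CC(C)(C)[Si](c1ccccc1)(c1ccccc1)OC[C@H](C)CC(=C)C[C@@]1(C)OC(=O)C=C1
F2 | step 10 | triethylsilyl peroxide of the tertiary carbon of F1 after Markovnikov hydroperoxidation, both epimers | CC(C)(C)[Si](c1ccccc1)(c1ccccc1)OC[C@H](C)CC(C)(OO[Si](CC)(CC)CC)C[C@@]1(C)OC(=O)C=C1
F3 | step 10 | tertiary hydroperoxide from F2, both epimers | CC(C)(C)[Si](c1ccccc1)(c1ccccc1)OC[C@H](C)CC(C)(OO)C[C@@]1(C)OC(=O)C=C1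
F4 | step 10 | (3S,4aR,7aR) epimer of 17 | CC(C)(C)[Si](c1ccccc1)(c1ccccc1)OC[C@H](C)C[C@@]1(C)C[C@@]2(C)OC(=O)C[C@H]2OO1
F5 | step 15 | (E)-(3-methylhex-2-en-4-yn-1-yl)benzene | CC#C/C(C)=C/Cc1ccccc1
F6 | step 15 | chlorobis(cyclopentadienyl)[(2E,4E)-4-methyl-6-phenylhexa-2,4-dien-2-yl]zirconium | C/C(=C\C(C)=C\Cc1ccccc1)[Zr](Cl)(C1C=CC=C1)C1C=CC=C1
F7 | step 9 | dimethyl ketal of 14 | CC(C)(C)[Si](c1ccccc1)(c1ccccc1)OC[C@H](C)CC(OC)(OC)C[C@@]1(C)OC(=O)C=C1
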